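## Analysis of the target

The target is a tetraprenylated (geranylgeranyl-derived) methylhydroquinone. Its side chain is numbered C1 to C15 along the backbone, with the branch carbon C3' on C3, one methyl group each on C7 and C11 and two on C15; it hangs from the arene through C1 and carries oxygen at C2, C3, C3', C4, C7 and C9. The oxygens on C7 and C9 both end on C4, so C4–C5–C6–C7–O is an oxolane and C4–O–C9–C8–C7–O a 1,3-dioxane; together they form a 2,8-dioxabicyclo[3.2.1]octane with bridgeheads C4 and C7. There are five stereocentres, C2 (R, secondary acetate), C3 (S, tertiary carbinol), C4 (R, ketal), C7 (R) and C9 (S), and the C10=C11 olefin is E. C4 and C7 are tied together by the bicycle, so a given C7 allows only one C4, and C9 holds its dienyl chain equatorial on the dioxane chair, away from the C5–C6 bridge. C2 and C3 lie outside the bicycle; C3 is a fully substituted carbinol between C2 and the quaternary ketal carbon, and no ring relays its configuration. The sensitive groups are the free hydroquinone (air, oxidants), the two acetates (base, hydride, organometallics), the allylic C9–O bond of the ketal and the two trisubstituted olefins (acid, cations). The strategy rests on C9 being both the allylic carbon next to C10=C11 and a ring atom of the dioxane: its oxygen can arrive from C11 by a 1,3-shift, and the ring then selects its configuration.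

## Retrosynthetic reasoning

**Hydroquinone (28 ⇒ 27 ⇒ 26).** The two phenolic O–H bonds are traced back to O–CH3. The dimethyl ether is inert to every base, hydride and Lewis acid used earlier and comes with commercial bromide 4. The forward step is an oxidative demethylation to quinone 27 and a mild reduction, which must leave the acetates and the ketal alone.

**Acetates and diol (26 ⇒ 25 ⇒ 24).** The two acyl C–O bonds are cut, and the C2/C3 diol is then returned to its isopropylidene ketal. The acetates can only go on after the last hydride step. The forward reactions must hydrolyse a dioxolane next to the bicyclic ketal and acylate the primary and secondary hydroxyls while the hindered tertiary C3 hydroxyl stays free.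

**C3' oxidation level (24 ⇒ 23).** The hydroxymethyl group is traced back to a methyl ester. During the key step C3 therefore carries an ester rather than a protected alcohol, for three reasons:
- the ester is the group that makes C3 nucleophilic in the earlier aldol and needs no protecting group;
- it makes C4 electron-poor, which favours the hemiketal and slows ionisation of the finished ketal at C4;
- it can be reduced only once the ketal protects C4, so no redox detour at C4 is needed.

**Key disconnection (23 ⇒ 22).** The O–C9 bond and both C4–O bonds are cut, opening both rings to the acyclic C4-keto C7,C11-diol 22 with an (E)-C9=C10 olefin. One catalytic step then closes two rings and sets C4 and C9, and the precursor needs no control at C11. The forward reaction must move the tertiary hydroxyl from C11 to C9, hold C4 as a hemiketal with the C7 oxygen and close the dioxane. C4 follows from C7 through the bridge and C9 from the equatorial preference under reversible conditions. The geometry of the new C10=C11 bond is not fixed by the ring; it depends only on methyl rather than methylene lying cis to C9, and this is the least secured selectivity of the plan.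

**C4 ketone and C7 hydroxyl (22 ⇒ 21 ⇒ 20).** The ketone is traced back to a carbinol and the C7 hydroxyl to its triethylsilyl ether. A C4 ketone would not survive hydroboration or a Grignard addition, so C4 stays a secondary alcohol until every C–C bond is made. It is then the only oxidisable hydroxyl, the other two being tertiary.

**C11–C12 bond (20 ⇒ 17 + 19).** Cutting next to the carbinol carbon gives enone 17 and Grignard reagent 19 (from bromide 18). The forward 1,2-addition must avoid conjugate addition, γ-deprotonation and the hindered ester. C11 is formed as both epimers.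

**C9=C10 and C9 oxygenation (17 ⇒ 15 + 16; 15 ⇒ 14 ⇒ 12).** The (E)-enone comes from aldehyde 15 and stabilised phosphorane 16, and the aldehyde from anti-Markovnikov hydration of the vinyl group of 12 and oxidation. Neutral olefination and an oxoammonium oxidation are chosen because 12 to 15 carry an ester and a β-hydroxy ester that would not tolerate acetylide or hydride chemistry.

**C3–C4 bond (12 ⇒ 6 + 10).** The bond between the quaternary C3 and the carbinol C4 is cut to the enolate 11 of dioxolane ester 6 and aldehyde 10. The aldol must form the C3 stereocentre; the dioxolane ring lets the C2 substituent direct the aldehyde to the opposite face. The original C3 configuration of 6 is erased on enolisation, so only C2 has to be made enantiopure.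

**C4–C9 segment (10 ⇒ 8 ⇒ 7).** Aldehyde 10 is (R)-linalool 7 after silylation and cleavage of its trisubstituted olefin. C7 comes from the chiral pool with the right configuration and the vinyl group becomes C8–C9. The silyl ether keeps the aldehyde open-chain, where the free alcohol would close to a lactol.

**Northern ester (6 ⇒ 3 + 5; 5 ⇒ 4; 3 ⇒ 2 ⇒ 1).** The bond between the arene and C1 is cut to triflate 3 and the Grignard reagent 5 of bromide 4. Triflate 3 comes from the D-tartrate acetonide 1 by reduction of one ester. Diester 1 supplies C2 (R) without any asymmetric step.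

## Alternatives that were turned down

**Alternative 1:** Only the C4–O9 bond is cut, and it is made last by C–H functionalisation. Under Ir(ppy)3 and visible light the C9 N-alkoxyphthalimide A2 would give the C9 alkoxy radical, which must abstract the C4 hydrogen through a seven-membered transition state. The C4 radical is then oxidised and captured by the C9 hydroxyl to give the aryl dimethyl ether A1, which is the same compound as 26.
- For: both acetates are in place before the ketal forms, so no protecting-group steps follow, and the C10=C11 geometry and C9 are built beforehand by ordinary methods. On olefin geometry this alternative is stronger than the chosen route.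
- Against: the oxygen radical at C9 has a six-membered path to the allylic hydrogens of the C11 methyl group, which should outrun the longer shift to C4. The C4–H bond is electron-poor because of the oxygens on C3, a mismatch for an electrophilic radical, and oxidising the resulting radical to a cation is disfavoured for the same reason. β-Scission next to the olefin also competes.
- Against: A2 needs the oxolane with the C4 hydrogen cis to the C8 arm (a stereocentre set only to be destroyed) and C9 set with full reagent control.
- Comparison: the chosen route sets C4 and C9 in one equilibrating step from a precursor with an uncontrolled C11 and needs fewer controlled centres; in exchange it accepts a protecting-group endgame.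

**Alternative 2:** The C3–C3' bond is cut on the C3 ketone A4, which already carries the bicycle. Dimethylsulfonium methylide would add to the ketone and the betaine close to spiro-oxirane A3; acetate opening at the CH2 terminus would then give the tertiary carbinol and primary acetate directly.
- For: it is the shortest way to the CH2OAc/tertiary OH motif, and on endgame economy it beats the chosen route.
- Against: the ketone lies between two oxygenated stereocentres, C2 with its silyloxy group and the ketal carbon with two oxygens. The polar addition models therefore disagree, and an irreversible small nucleophile cannot be corrected afterwards.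
- Against: C2 is enolisable under the basic ylide, and the neopentyl-type ketone may be deprotonated instead of attacked.
- Against: it does not say how the ketal, C9 and the olefin are made, so that problem remains.
- Comparison: the chosen route sets C3 in a ring-controlled enolate aldol, where one adjacent substituent decides the face, and it solves the ketal in the same plan.

**Alternative 3:** Both C–O bonds at C2 and C3 are cut to the (Z)-allylic alcohol A6. Ti(OiPr)4, diethyl tartrate and t-BuOOH would give epoxy alcohol A5, which must then be opened at C2 by an oxygen nucleophile with inversion.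
- For: reagent control gives a predictable absolute configuration, only the allylic alcohol is epoxidised so the chain olefins are safe, and no acidic acetonide cleavage is needed. On these points it is as good as or better than the chosen route.
- Against: A6 needs a trisubstituted olefin of defined Z geometry on the quaternary ketal carbon, for which no reliable olefination is evident.
- Against: the bulky 2-substituent and the chiral ketal make the epoxidation slow and possibly mismatched.
- Against: the opening at C2 has to compete with attack of the electron-rich arene or its ortho methoxy group two atoms away, and with opening at the more substituted C3.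
- Comparison: at least three selective steps follow ketal assembly, whereas the chosen route takes C2 from tartrate and sets C3 before the sensitive ketal exists.

Key step: step 13

Remark on the chemistry: positions follow the chain numbering C1–C15 (C3' is the carbon on C3 that becomes CH2OAc); the dioxolane ring carbons C4 and C5 of the systematic names are chain C3 and C2.
Remark on the chemistry: C4 (steps 6–11) and C11 (from step 10) are carried as epimer mixtures because both centres are erased later; the CIP descriptor at chain C3 changes between 12 and 22 because priorities change, not the geometry.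
Remark on the chemistry: in step 7 the hindered C4 hydroxyl is assumed to stay free in borane 13; any O-borinate would be cleaved in the oxidative work-up.

## Steps

Step 1
Reactants: 1 dimethyl 2,3-O-isopropylidene-D-tartrate
Product: 2 methyl (4S,5R)-5-(hydroxymethyl)-2,2-dimethyl-1,3-dioxolane-4-carboxylate
Conditions: NaBH4 (0.6 equiv), MeOH, 0 °C
Reagents that add atoms: none
Why: Partial hydride reduction of an α-alkoxy diester; the two esters are equivalent by symmetry, so with limiting NaBH4 the mono-alcohol should predominate, and neither stereocentre is touched.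

Step 2
Reactants: 2 hydroxy ester
Product: 3 methyl (4S,5R)-2,2-dimethyl-5-(trifluoromethanesulfonyloxymethyl)-1,3-dioxolane-4-carboxylate
Conditions: Tf2O, pyridine, CH2Cl2, −20 °C
Reagents that add atoms: trifluoromethanesulfonic anhydride, O=S(=O)(OS(=O)(=O)C(F)(F)F)C(F)(F)F
Why: Sulfonylation of a primary alcohol; the triflate is chosen because it couples with Grignard reagents under copper catalysis at temperatures where the ester is inert, and it is used crude.

Step 3
Reactants: 3 triflate; 4 1-bromo-2,5-dimethoxy-4-methylbenzene
Product: 6 methyl (4S,5R)-5-[(2,5-dimethoxy-4-methylphenyl)methyl]-2,2-dimethyl-1,3-dioxolane-4-carboxylate, via Grignard reagent 5 (not isolated)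
Conditions: Mg, THF, rt; then 3, CuBr·SMe2 (10 mol %), THF, −40 °C
Reagents that add atoms: none
Why: Copper-catalysed cross-coupling of an aryl Grignard reagent with a primary alkyl triflate, which should be complete at −40 °C before the ester is attacked; C2 is not involved and keeps its configuration.

Step 4
Reactants: 7 (R)-linalool
Product: 8 (R)-linalool triethylsilyl ether
Conditions: Et3SiOTf, 2,6-lutidine, CH2Cl2, 0 °C
Reagents that add atoms: triethylsilyl trifluoromethanesulfonate, CC[Si](CC)(CC)OS(=O)(=O)C(F)(F)F
Why: Silyl triflate silylation of a tertiary alcohol under non-ionising basic conditions; the ether keeps the later C4 aldehyde open-chain and lasts until step 11.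

Step 5
Reactants: 8 (R)-linalool triethylsilyl ether
Product: 10 (4R)-4-methyl-4-(triethylsilyloxy)hex-5-enal, via ozonide 9 (not isolated)
Conditions: O3 (1 equiv), CH2Cl2, −78 °C; then PPh3, −78 °C to rt
Reagents that add atoms: ozone, [O-][O+]=O
Why: Chemoselective ozonolysis with reductive work-up; the electron-rich trisubstituted olefin reacts far faster than the vinyl group, which is hindered and deactivated by the allylic silyloxy quaternary carbon.

Step 6
Reactants: 6 dioxolane ester; 10 aldehyde
Product: 12 methyl (4R,5R)-5-[(2,5-dimethoxy-4-methylphenyl)methyl]-4-[(4R)-1-hydroxy-4-methyl-4-(triethylsilyloxy)hex-5-en-1-yl]-2,2-dimethyl-1,3-dioxolane-4-carboxylate (both C4 carbinol epimers), via lithium enolate 11 (not isolated)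
Conditions: LiN(iPr)2, THF, −78 °C; then 10, −78 °C; AcOH quench at −78 °C
Reagents that add atoms: none
Why: Aldol addition of an ester lithium enolate; the aldehyde attacks the planar C3 on the ring face opposite the C2 benzyl group, so the new C3–C4 bond is trans and the ester cis to that group, which is the target's C3 configuration. β-Elimination of the ring oxygen is slow at −78 °C because that C–O bond lies near the nodal plane of the enolate.

Step 7
Reactants: 12 aldol adduct
Product: 14 C4,C9-diol (primary alcohol at C9), via alkylborane 13 (not isolated)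
Conditions: 9-BBN-H, THF, 0 to 40 °C; then 30% H2O2, aq NaOAc, 0 °C to rt
Reagents that add atoms: hydrogen peroxide, OO
Why: Hydroboration–oxidation; 9-BBN adds anti-Markovnikov to the only olefin and does not reduce the ester, and the buffered peroxide work-up spares the β-hydroxy ester from retro-aldol cleavage.

Step 8
Reactants: 14 diol
Product: 15 C9 aldehyde with free C4 hydroxyl
Conditions: TEMPO (10 mol %), PhI(OAc)2, CH2Cl2, rt
Reagents that add atoms: none
Why: Oxoammonium (TEMPO) oxidation, which takes the unhindered primary alcohol and leaves the secondary C4 hydroxyl beside the quaternary C3.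

Step 9
Reactants: 15 aldehyde; 16 1-(triphenylphosphoranylidene)propan-2-one
Product: 17 (E)-enone (methyl ketone at C11)
Conditions: toluene, 70 °C
Reagents that add atoms: none
Why: Wittig olefination with a stabilised ylide, which gives the (E)-enone and is neutral enough not to eliminate the β-silyloxy aldehyde or disturb the β-hydroxy ester.

Step 10
Reactants: 17 enone; 18 5-bromo-2-methylpent-2-ene
Product: 20 tertiary allylic alcohol at C11 (both C11 epimers), via Grignard reagent 19 (not isolated)
Conditions: Mg, THF, rt; CeCl3, THF, −78 °C; then 17, −78 °C; aq NH4Cl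
Reagents that add atoms: none
Why: 1,2-Addition of a CeCl3-activated Grignard reagent to an enone; the weakly basic reagent should avoid conjugate addition and γ-deprotonation, the ester on the quaternary C3 is too hindered to react at −78 °C, and one extra equivalent is consumed by the C4 hydroxyl.

Step 11
Reactants: 20 silyl ether
Product: 21 C4,C7,C11-triol
Conditions: HF·pyridine, pyridine, THF, 0 °C to rt
Reagents that add atoms: none
Why: Fluoride desilylation of the tertiary triethylsilyl ether; the pyridine buffer protects the tertiary allylic alcohol and the acetonide.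

Step 12
Reactants: 21 triol
Product: 22 methyl (4S,5R)-4-[(4R,6E)-4,8-dihydroxy-4,8,12-trimethyltrideca-6,11-dienoyl]-5-[(2,5-dimethoxy-4-methylphenyl)methyl]-2,2-dimethyl-1,3-dioxolane-4-carboxylate (C11 epimers; in equilibrium with its C4 hemiketal)
Conditions: Dess–Martin periodinane, NaHCO3, CH2Cl2, 0 °C to rt
Reagents that add atoms: none
Why: Dess–Martin oxidation of the only secondary alcohol; the two tertiary alcohols cannot be oxidised, and a chromium-free oxidant avoids oxidative transposition of the allylic one.

Step 13
Reactants: 22 keto diol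
Product: 23 methyl (4S,5R)-5-[(2,5-dimethoxy-4-methylphenyl)methyl]-4-{(1R,3S,5R)-3-[(1E)-2,6-dimethylhepta-1,5-dien-1-yl]-5-methyl-2,8-dioxabicyclo[3.2.1]octan-1-yl}-2,2-dimethyl-1,3-dioxolane-4-carboxylate
Conditions: Re2O7 (5 mol %), CH2Cl2, 0 °C to rt
Reagents that add atoms: none
Why: Re2O7 forms the perrhenate ester of the tertiary C11 hydroxyl, which passes the oxygen to C9 by a [3,3] shift or through the allyl cation ion pair and creates the C10=C11 olefin; the closest known reaction type is the Re2O7-catalysed 1,3-transposition of allylic alcohols with capture by a hemiketal from a pendant ketone. The oxolane closes by 5-exo-trig addition of the C7 hydroxyl to the C4 carbonyl, favoured here because the ester and ring oxygens on C3 make C4 electron-poor. The 1,3-dioxane closes by 6-exo-trig attack of the hemiketal hydroxyl on the C9 terminus of the allyl cation or its C9 perrhenate; 6-endo-trig addition of a C9 hydroxyl to the oxolanyl oxocarbenium ion makes the same bonds but is less likely at this electron-poor C4. C4 is controlled by C7, since with both rings sharing the C5–C6 bridge only the (R) ketal carbon is geometrically possible. C9 is controlled thermodynamically: every step is reversible and only the (9S) epimer places the dienyl chain equatorial on the dioxane chair, so both C11 epimers and both C9 epimers should converge. The step also needs E geometry at C10=C11 and chemoselectivity over the C14=C15 olefin. The E isomer is favoured only because methyl rather than the methylene chain then lies cis to C9, the weakest of the controls. Low temperature and little catalyst are meant to keep cation–olefin cyclisation and ether formation from O7 to C11 slower than the intramolecular capture.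

Step 14
Reactants: 23 ketal ester
Product: 24 primary alcohol at C3' (ketal and acetonide intact)
Conditions: LiAlH4, THF, 0 °C
Reagents that add atoms: none
Why: Hydride reduction of the ester to the primary alcohol; the ketal now protects C4, and acetonide, aryl ethers and isolated olefins are inert to LiAlH4.

Step 15
Reactants: 24 acetonide alcohol
Product: 25 (2S,3R)-4-(2,5-dimethoxy-4-methylphenyl)-2-{(1R,3S,5R)-3-[(1E)-2,6-dimethylhepta-1,5-dien-1-yl]-5-methyl-2,8-dioxabicyclo[3.2.1]octan-1-yl}butane-1,2,3-triol
Conditions: AcOH/H2O (4:1), 40 °C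
Reagents that add atoms: none
Why: Acid-catalysed hydrolysis of the isopropylidene ketal; the bicyclic ketal should persist because its C4 cation is destabilised by the oxygens on C3 and because it is the thermodynamic form of the keto diol, and dilute AcOH is too weak to hydrate the trisubstituted olefins.

Step 16
Reactants: 25 triol
Product: 26 C2,C3'-diacetate with free tertiary C3 hydroxyl (aryl dimethyl ether of the target)
Conditions: Ac2O, pyridine, DMAP (cat.), CH2Cl2, 0 °C
Reagents that add atoms: acetic anhydride, CC(=O)OC(C)=O
Why: DMAP-catalysed acylation of the primary and secondary hydroxyls; the tertiary C3 hydroxyl, flanked by the quaternary ketal carbon, should not react at 0 °C.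

Step 17
Reactants: 26 diacetate
Product: 28 target hydroquinone CNP0160303.2, via quinone 27 (not isolated)
Conditions: (NH4)2Ce(NO3)6, MeCN/H2O, 0 °C; then aq Na2S2O4, EtOAc, rt
Reagents that add atoms: water, O
Why: Oxidative demethylation of the 1,4-dimethoxyarene by tetravalent cerium to the quinone, then dithionite reduction to the hydroquinone; the arene is oxidised well before the olefins, and the short, cold exposure should spare the acetates and the ketal.

## Compound list

1 | dimethyl (4S,5S)-2,2-dimethyl-1,3-dioxolane-4,5-dicarboxylate | COC(=O)[C@H]1OC(C)(C)O[C@@H]1C(=O)OC | starting material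
2 | methyl (4S,5R)-5-(hydroxymethyl)-2,2-dimethyl-1,3-dioxolane-4-carboxylate | COC(=O)[C@H]1OC(C)(C)O[C@@H]1CO | intermediate
3 | methyl (4S,5R)-2,2-dimethyl-5-{[(trifluoromethanesulfonyl)oxy]methyl}-1,3-dioxolane-4-carboxylate | COC(=O)[C@H]1OC(C)(C)O[C@@H]1COS(=O)(=O)C(F)(F)F | intermediate
4 | 1-bromo-2,5-dimethoxy-4-methylbenzene | COc1cc(Br)c(OC)cc1C | starting material
5 | (2,5-dimethoxy-4-methylphenyl)magnesium bromide | COc1cc([Mg]Br)c(OC)cc1C | intermediate
6 | methyl (4S,5R)-5-[(2,5-dimethoxy-4-methylphenyl)methyl]-2,2-dimethyl-1,3-dioxolane-4-carboxylate | COC(=O)[C@H]1OC(C)(C)O[C@@H]1Cc1cc(OC)c(C)cc1OC | intermediate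
7 | (R)-linalool, (3R)-3,7-dimethylocta-1,6-dien-3-ol | C=C[C@](C)(O)CCC=C(C)C | starting material
8 | triethyl{[(3R)-3,7-dimethylocta-1,6-dien-3-yl]oxy}silane | C=C[C@](C)(O[Si](CC)(CC)CC)CCC=C(C)C | intermediate
9 | 3,3-dimethyl-5-{(3R)-3-methyl-3-[(triethylsilyl)oxy]pent-4-en-1-yl}-1,2,4-trioxolane | C=C[C@](C)(O[Si](CC)(CC)CC)CCC1OOC(C)(C)O1 | intermediate
10 | (4R)-4-methyl-4-[(triethylsilyl)oxy]hex-5-enal | C=C[C@](C)(O[Si](CC)(CC)CC)CCC=O | intermediate
11 | lithium {(5R)-5-[(2,5-dimethoxy-4-methylphenyl)methyl]-2,2-dimethyl-1,3-dioxolan-4-ylidene}(methoxy)methanolate | COC([O-])=C1OC(C)(C)O[C@@H]1Cc1cc(OC)c(C)cc1OC.[Li+] | intermediate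
12 | methyl (4R,5R)-5-[(2,5-dimethoxy-4-methylphenyl)methyl]-4-[(4R)-1-hydroxy-4-methyl-4-(triethylsilyloxy)hex-5-en-1-yl]-2,2-dimethyl-1,3-dioxolane-4-carboxylate (epimers at the carbinol carbon) | COC(=O)[C@@]1(OC(C)(C)O[C@@H]1Cc1cc(OC)c(C)cc1OC)C(O)CC[C@@](C)(O[Si](CC)(CC)CC)C=C | intermediate
13 | B-alkyl-9-borabicyclo[3.3.1]nonane from 12 (boron on the terminal carbon C9) | COC(=O)[C@@]1(OC(C)(C)O[C@@H]1Cc1cc(OC)c(C)cc1OC)C(O)CC[C@@](C)(O[Si](CC)(CC)CC)CCB1C2CCCC1CCC2 | intermediate
14 | methyl (4R,5R)-4-[(4R)-1,6-dihydroxy-4-methyl-4-(triethylsilyloxy)hexyl]-5-[(2,5-dimethoxy-4-methylphenyl)methyl]-2,2-dimethyl-1,3-dioxolane-4-carboxylate | COC(=O)[C@@]1(OC(C)(C)O[C@@H]1Cc1cc(OC)c(C)cc1OC)C(O)CC[C@@](C)(O[Si](CC)(CC)CC)CCO | intermediate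
15 | methyl (4R,5R)-5-[(2,5-dimethoxy-4-methylphenyl)methyl]-4-[(4R)-1-hydroxy-4-methyl-6-oxo-4-(triethylsilyloxy)hexyl]-2,2-dimethyl-1,3-dioxolane-4-carboxylate | COC(=O)[C@@]1(OC(C)(C)O[C@@H]1Cc1cc(OC)c(C)cc1OC)C(O)CC[C@@](C)(O[Si](CC)(CC)CC)CC=O | intermediate
16 | 1-(triphenyl-λ5-phosphanylidene)propan-2-one | CC(=O)C=P(c1ccccc1)(c1ccccc1)c1ccccc1 | starting material
17 | methyl (4R,5R)-5-[(2,5-dimethoxy-4-methylphenyl)methyl]-4-[(4R,6E)-1-hydroxy-4-methyl-8-oxo-4-(triethylsilyloxy)non-6-en-1-yl]-2,2-dimethyl-1,3-dioxolane-4-carboxylate | COC(=O)[C@@]1(OC(C)(C)O[C@@H]1Cc1cc(OC)c(C)cc1OC)C(O)CC[C@@](C)(O[Si](CC)(CC)CC)C/C=C/C(C)=O | intermediate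
18 | 5-bromo-2-methylpent-2-ene | CC(C)=CCCBr | starting material
19 | (4-methylpent-3-en-1-yl)magnesium bromide | CC(C)=CCC[Mg]Br | intermediate
20 | methyl (4R,5R)-4-[(4R,6E)-1,8-dihydroxy-4,8,12-trimethyl-4-(triethylsilyloxy)trideca-6,11-dien-1-yl]-5-[(2,5-dimethoxy-4-methylphenyl)methyl]-2,2-dimethyl-1,3-dioxolane-4-carboxylate (epimers at C1' and C8' of the side chain) | COC(=O)[C@@]1(OC(C)(C)O[C@@H]1Cc1cc(OC)c(C)cc1OC)C(O)CC[C@@](C)(O[Si](CC)(CC)CC)C/C=C/C(C)(O)CCC=C(C)C | intermediate
21 | methyl (4R,5R)-5-[(2,5-dimethoxy-4-methylphenyl)methyl]-2,2-dimethyl-4-[(4R,6E)-1,4,8-trihydroxy-4,8,12-trimethyltrideca-6,11-dien-1-yl]-1,3-dioxolane-4-carboxylate | COC(=O)[C@@]1(OC(C)(C)O[C@@H]1Cc1cc(OC)c(C)cc1OC)C(O)CC[C@@](C)(O)C/C=C/C(C)(O)CCC=C(C)C | intermediate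
22 | methyl (4S,5R)-4-[(4R,6E)-4,8-dihydroxy-4,8,12-trimethyltrideca-6,11-dienoyl]-5-[(2,5-dimethoxy-4-methylphenyl)methyl]-2,2-dimethyl-1,3-dioxolane-4-carboxylate (C11 epimers) | COC(=O)[C@@]1(OC(C)(C)O[C@@H]1Cc1cc(OC)c(C)cc1OC)C(=O)CC[C@@](C)(O)C/C=C/C(C)(O)CCC=C(C)C | intermediate
23 | methyl (4S,5R)-5-[(2,5-dimethoxy-4-methylphenyl)methyl]-4-{(1R,3S,5R)-3-[(1E)-2,6-dimethylhepta-1,5-dien-1-yl]-5-methyl-2,8-dioxabicyclo[3.2.1]octan-1-yl}-2,2-dimethyl-1,3-dioxolane-4-carboxylate | COC(=O)[C@@]1(OC(C)(C)O[C@@H]1Cc1cc(OC)c(C)cc1OC)[C@]23CC[C@](C)(C[C@@H](/C=C(\C)CCC=C(C)C)O2)O3 | intermediate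
24 | [(4S,5R)-5-[(2,5-dimethoxy-4-methylphenyl)methyl]-4-{(1R,3S,5R)-3-[(1E)-2,6-dimethylhepta-1,5-dien-1-yl]-5-methyl-2,8-dioxabicyclo[3.2.1]octan-1-yl}-2,2-dimethyl-1,3-dioxolan-4-yl]methanol | OC[C@@]1(OC(C)(C)O[C@@H]1Cc1cc(OC)c(C)cc1OC)[C@]23CC[C@](C)(C[C@@H](/C=C(\C)CCC=C(C)C)O2)O3 | intermediate
25 | (2S,3R)-4-(2,5-dimethoxy-4-methylphenyl)-2-{(1R,3S,5R)-3-[(1E)-2,6-dimethylhepta-1,5-dien-1-yl]-5-methyl-2,8-dioxabicyclo[3.2.1]octan-1-yl}butane-1,2,3-triol | OC[C@](O)([C@@H](Cc1cc(OC)c(C)cc1OC)O)[C@]12CC[C@](C)(C[C@@H](/C=C(\C)CCC=C(C)C)O1)O2 | intermediate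
26 | (2S,3R)-4-(2,5-dimethoxy-4-methylphenyl)-2-{(1R,3S,5R)-3-[(1E)-2,6-dimethylhepta-1,5-dien-1-yl]-5-methyl-2,8-dioxabicyclo[3.2.1]octan-1-yl}-2-hydroxybutane-1,3-diyl diacetate | CC(=O)OC[C@](O)([C@@H](Cc1cc(OC)c(C)cc1OC)OC(C)=O)[C@]12CC[C@](C)(C[C@@H](/C=C(\C)CCC=C(C)C)O1)O2 | intermediate
27 | (2S,3R)-2-{(1R,3S,5R)-3-[(1E)-2,6-dimethylhepta-1,5-dien-1-yl]-5-methyl-2,8-dioxabicyclo[3.2.1]octan-1-yl}-2-hydroxy-4-(4-methyl-3,6-dioxocyclohexa-1,4-dien-1-yl)butane-1,3-diyl diacetate | CC(=O)OC[C@](O)([C@@H](CC3=CC(=O)C(C)=CC3=O)OC(C)=O)[C@]12CC[C@](C)(C[C@@H](/C=C(\C)CCC=C(C)C)O1)O2 | intermediate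
28 | (2S,3R)-4-(2,5-dihydroxy-4-methylphenyl)-2-{(1R,3S,5R)-3-[(1E)-2,6-dimethylhepta-1,5-dien-1-yl]-5-methyl-2,8-dioxabicyclo[3.2.1]octan-1-yl}-2-hydroxybutane-1,3-diyl diacetate (CNP0160303.2) | CC(=O)OC[C@](O)([C@@H](Cc1cc(O)c(C)cc1O)OC(C)=O)[C@]12CC[C@](C)(C[C@@H](/C=C(\C)CCC=C(C)C)O1)O2 | target

## Step count and least certain steps

Total step count: 17 (steps 1–3 to ester 6, steps 4–5 to aldehyde 10, steps 6–17 from their union).
Longest linear sequence: 15 steps (1 → 28 through steps 1–3 and 6–17).

**Step 13 (key step).** The most likely failure is loss of geometric control at C10=C11. The ring sorts C9 but not the olefin: equilibration can favour E only by the small difference between methyl and methylene cis to C9. If the shift stays concerted and suprafacial, one C11 epimer maps onto 9S with 10E, but the other maps onto 9S with 10Z once the ketal has selected C9. Further losses can come from cyclisation of the allyl cation onto the C14=C15 olefin and from capture of the cation at C11 by the free C7 oxygen. A Z fraction could be resubmitted, since the allylic C9–O bond re-ionises, but the fallback removes the cause. It sets out from diol 14. Dess–Martin oxidation of both hydroxyls would give the C4-keto C9-aldehyde F1. Nozaki–Hiyama–Kishi coupling (CrCl2, catalytic NiCl2, DMSO) with (1E)-1-iodo-2,6-dimethylhepta-1,5-diene F2, available by Cp2ZrCl2-catalysed carboalumination with AlMe3 and iodination of the corresponding terminal enyne, adds only to the aldehyde and gives the C9 allylic alcohols F3 with the E olefin already in place. HF·pyridine and then camphorsulfonic acid in CH2Cl2 would free the C7 hydroxyl and close the ketal, directly for the 9S carbinol and through ionisation at C9 for the 9R carbinol, without any 1,3-shift. The fallback rejoins the route at 23.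

**Step 6 (aldol).** Face selection at C3 may be incomplete, because only one ring substituent differentiates the enolate faces. Enolate 11 may also open by β-elimination of the ring oxygen before it meets 10, or the aldolate may revert on warming. The fallback sets out from ester 6. Deprotonation in the presence of Me3SiCl traps the enolate at once as the trimethylsilyl ketene acetal F4, which is added to aldehyde 10 with BF3·OEt2 at −78 °C in a Mukaiyama aldol reaction through an open transition state; the silyl group is lost on work-up. The fallback rejoins at 12.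

**Step 10 (addition to the enone).** The Grignard reagent may act as a base (γ-deprotonation of the enone, retro-aldol cleavage of the magnesium aldolate at C3–C4) or attack the ester in spite of CeCl3. The fallback sets out from aldehyde 15 and reverses the roles of the two C11 substituents. Horner–Wadsworth–Emmons olefination (LiCl, iPr2NEt, MeCN) with dimethyl (6-methyl-2-oxohept-5-en-1-yl)phosphonate F5 would give the (E)-enone F6, which already carries the C12–C15 chain. The methyl group is then added with the non-basic, ketone-selective MeTi(OiPr)3. The fallback rejoins at 20.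

**Step 3 (triflate coupling).** The Grignard reagent may add to the activated ester, or the β-alkoxy triflate may decompose before the copper-mediated substitution. The fallback sets out from alcohol 2. Dess–Martin oxidation would give methyl (4S,5S)-5-formyl-2,2-dimethyl-1,3-dioxolane-4-carboxylate F7. Grignard reagent 5 adds to the aldehyde at −78 °C, far faster than to the ester, to give the benzylic carbinols F8. Hydrogenolysis (H2, Pd/C, EtOAc/AcOH) removes the electron-rich benzylic hydroxyl. The fallback rejoins at 6.

**Step 15 (acetonide hydrolysis).** Hydrolysis of the crowded dioxolane may be slower than acid-induced ionisation of the allylic C9–O bond, followed by elimination or cyclisation of the cation. The fallback sets out from keto diol 22 and removes the acetonide before the sensitive ketal exists. Aqueous CF3CO2H in THF hydrolyses the dioxolane; any ionisation at C11 at that stage feeds the same ketal-forming manifold, and a catalytic amount of Re2O7 completes the closure to the diol ketal ester F9 (methyl (2S,3R)-4-(2,5-dimethoxy-4-methylphenyl)-2-{(1R,3S,5R)-3-[(1E)-2,6-dimethylhepta-1,5-dien-1-yl]-5-methyl-2,8-dioxabicyclo[3.2.1]octan-1-yl}-2,3-dihydroxybutanoate). LiAlH4 then reduces the ester. The fallback rejoins at 25.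

## Further compounds

F1 | step 13 | methyl (4S,5R)-5-[(2,5-dimethoxy-4-methylphenyl)methyl]-2,2-dimethyl-4-[(4R)-4-methyl-6-oxo-4-(triethylsilyloxy)hexanoyl]-1,3-dioxolane-4-carboxylate | COC(=O)[C@@]1(OC(C)(C)O[C@@H]1Cc1cc(OC)c(C)cc1OC)C(=O)CC[C@@](C)(O[Si](CC)(CC)CC)CC=O
F2 | step 13 | (1E)-1-iodo-2,6-dimethylhepta-1,5-diene | I/C=C(\C)CCC=C(C)C
F3 | step 13 | methyl (4S,5R)-5-[(2,5-dimethoxy-4-methylphenyl)methyl]-4-[(4R,7E)-6-hydroxy-4,8,12-trimethyl-4-(triethylsilyloxy)trideca-7,11-dienoyl]-2,2-dimethyl-1,3-dioxolane-4-carboxylate (C9 epimers) | COC(=O)[C@@]1(OC(C)(C)O[C@@H]1Cc1cc(OC)c(C)cc1OC)C(=O)CC[C@@](C)(O[Si](CC)(CC)CC)CC(O)/C=C(\C)CCC=C(C)C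
F4 | step 6 | {(5R)-5-[(2,5-dimethoxy-4-methylphenyl)methyl]-2,2-dimethyl-1,3-dioxolan-4-ylidene}(methoxy)methoxy-trimethylsilane | COC(O[Si](C)(C)C)=C1OC(C)(C)O[C@@H]1Cc1cc(OC)c(C)cc1OC
F5 | step 10 | dimethyl (6-methyl-2-oxohept-5-en-1-yl)phosphonate | COP(=O)(CC(=O)CCC=C(C)C)OC
F6 | step 10 | methyl (4R,5R)-5-[(2,5-dimethoxy-4-methylphenyl)methyl]-4-[(4R,6E)-1-hydroxy-4,12-dimethyl-8-oxo-4-(triethylsilyloxy)trideca-6,11-dien-1-yl]-2,2-dimethyl-1,3-dioxolane-4-carboxylate | COC(=O)[C@@]1(OC(C)(C)O[C@@H]1Cc1cc(OC)c(C)cc1OC)C(O)CC[C@@](C)(O[Si](CC)(CC)CC)C/C=C/C(=O)CCC=C(C)C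
F7 | step 3 | methyl (4S,5S)-5-formyl-2,2-dimethyl-1,3-dioxolane-4-carboxylate | COC(=O)[C@H]1OC(C)(C)O[C@@H]1C=O
F8 | step 3 | methyl (4S,5R)-5-[(2,5-dimethoxy-4-methylphenyl)(hydroxy)methyl]-2,2-dimethyl-1,3-dioxolane-4-carboxylate (carbinol epimers) | COC(=O)[C@H]1OC(C)(C)O[C@@H]1C(O)c1cc(OC)c(C)cc1OC
F9 | step 15 | methyl (2S,3R)-4-(2,5-dimethoxy-4-methylphenyl)-2-{(1R,3S,5R)-3-[(1E)-2,6-dimethylhepta-1,5-dien-1-yl]-5-methyl-2,8-dioxabicyclo[3.2.1]octan-1-yl}-2,3-dihydroxybutanoate | COC(=O)[C@](O)([C@@H](Cc1cc(OC)c(C)cc1OC)O)[C@]12CC[C@](C)(C[C@@H](/C=C(\C)CCC=C(C)C)O1)O2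
A1 | alternative 1 | aryl dimethyl ether of the target (identical with 26) | CC(=O)OC[C@](O)([C@@H](Cc1cc(OC)c(C)cc1OC)OC(C)=O)[C@]23CC[C@](C)(C[C@@H](/C=C(\C)CCC=C(C)C)O2)O3
A2 | alternative 1 | C9 N-alkoxyphthalimide of the 2,5-disubstituted oxolane with a C4 hydrogen | CC(=O)OC[C@](O)([C@@H](Cc1cc(OC)c(C)cc1OC)OC(C)=O)[C@H]1CC[C@](C)(C[C@@H](/C=C(\C)CCC=C(C)C)ON2C(=O)c3ccccc3C2=O)O1
A3 | alternative 2 | C3 spiro-oxirane on the bicyclic ketal | CC(C)(C)[Si](C)(C)O[C@H](Cc1cc(OC)c(C)cc1OC)[C@@]4(CO4)[C@]23CC[C@](C)(C[C@@H](/C=C(\C)CCC=C(C)C)O2)O3
A4 | alternative 2 | C3 ketone (bridgehead acyl ketal) with C2 silyl ether | CC(C)(C)[Si](C)(C)O[C@H](Cc1cc(OC)c(C)cc1OC)C(=O)[C@]23CC[C@](C)(C[C@@H](/C=C(\C)CCC=C(C)C)O2)O3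
A5 | alternative 3 | 2,3-epoxy alcohol on the bicyclic ketal | OC[C@@]1(O[C@H]1Cc2cc(OC)c(C)cc2OC)[C@]34CC[C@](C)(C[C@@H](/C=C(\C)CCC=C(C)C)O3)O4
A6 | alternative 3 | (Z)-C2=C3 allylic alcohol on the bicyclic ketal | OC/C(=C/Cc1cc(OC)c(C)cc1OC)[C@]23CC[C@](C)(C[C@@H](/C=C(\C)CCC=C(C)C)O2)O3
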